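The numbers in the tables were computed for an exercise, noise included.

The leftover comes first. If each impurity takes one free catalyst, which no earlier run tests, the flask keeps 0.163 mM of working catalyst and the noon run kept 0.263 mM.

| flask | starting material | reagent | free catalyst | impurity | remark | time |
|---|---|---|---|---|---|---|
| noon | 0.050 M (in portions, 4) | 0.065 M | 0.30 mM | 37 µM | run made earlier; portions every 80 s |  |
| flask | 0.050 M (in portions, 4) | 0.0650 M | 0.20 mM | 37 µM | the portions of starting material follow each other after 80 s, the first at the start | 5.0 min |

- noon (time / s: target / %): 10.0: 1.9; 20.0: 4.2; 40.0: 8.3; 60.0: 11.9

(standard deviation of a reading: 0.3 percentage points)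

* the state of affairs at 5.0 min: stopped, and by what, or still going (it is still moving / the reagent has run out first / forward and back rates have come level / all of the starting material has reacted / no working catalyst is left)
* how much target there is at 5.0 min, in percent of the starting material charged
* amount of target if the flask were left three thousand times as long, in percent of the starting material charged

- the reaction counts as stopped when no species that holds the starting material changes by six tenths of a point or more over the second half of the time
- no earlier run changes the charge of free catalyst; that part of a forecast is a guess

Where can the flask end? With [reagent] = 0.0650 M against a whole charge of 0.050 M of starting material, and if one reagent is used per target, starting material is the limiting reagent. The charges therefore allow complete conversion, with 0.0150 M of reagent over.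

How fast does it get there? The noon reading of 11.9% at 60.0 s gives the turnover rate (turnover frequency), the target made per second per working catalyst, as 0.377 s⁻¹. This is a reading, a mean over the noon run's first 60.0 s, taken with a quarter of the charge in.

Is 5.0 min enough? At that rate the flask's working catalyst needs 13.6 min for the whole charge, so your own reckoning says it is still moving, with 36.9% of target at 5.0 min.

The forecast says "it is still moving", with 40% of target (29% to 48%) and 92% in the long run (60% to 100%), holding that “Later portions keep the catalyst saturated”.

The flask gives "it is still moving", with 48.8% of target and 100% in the long run.

    starting material + free catalyst → catalyst intermediate A (k = 65.0 L mol⁻¹ s⁻¹)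
    free catalyst + impurity → spent catalyst (k = 19000 L mol⁻¹ s⁻¹)
    reagent + catalyst intermediate A ⇌ catalyst intermediate B (K = 1400 L mol⁻¹, k = 39.0 L mol⁻¹ s⁻¹)
    catalyst intermediate B → free catalyst + target (k = 1.70 s⁻¹)

Spent catalyst in the flask stands at 18.5% of the catalyst at 5.00 min, and the impurity charge is 18.5% of the catalyst charge. The flask's mean turnover rate over 5.0 min comes to 0.499 s⁻¹, above the noon reading of 0.377 s⁻¹. The same flask with 0.12 M of starting material gives 27.4% of target, a mean turnover rate of 0.672 s⁻¹.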